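**Strategy.** The tetrahydrofuran ring (O1, C2–C5) carries three contiguous stereocentres: C2 (aryl), C3 (acetoxymethyl) and the fully substituted C4 (hydroxyl, benzyl). The plan cuts C2–C3 and C4–C5 and treats the C4 hydroxyl as a former formyl group. A Prins cyclisation–pinacol ring contraction of an (R)-configured, (E)-trisubstituted allylic 1,2-diol with O-benzylvanillin then forms the ring, both C–C bonds and all three stereocentres in one operation. The diol, a 3-benzylpent-3-ene-1,2-diol with a silyloxy group at C5, is built from (S)-glycerate; its alkene geometry is fixed by trans-hydroalumination–iodination and Negishi coupling. Baeyer–Villiger oxidation, acetylation and hydrogenolysis finish the synthesis.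

Key step: step 8

Remark: tetrahydrofuran positions are numbered as in the target throughout (O1, C2 aryl, C3, C4, C5), and the carbinol oxygen is taken to sit equatorial in the chair of step 8, which makes the (S)-glycerate the correct enantiomeric series.

**Route**

Step 1
Reactants: 1 methyl (S)-2,2-dimethyl-1,3-dioxolane-4-carboxylate
Product: 3 (R)-4-ethynyl-2,2-dimethyl-1,3-dioxolane, via dioxolane carbaldehyde 2 (not isolated)
Conditions: DIBAL-H (1.1 equiv), CH2Cl2, −78 °C; then MeOH, K2CO3, dimethyl (1-diazo-2-oxopropyl)phosphonate, 0 °C → rt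
Reagents that add atoms: dimethyl (1-diazo-2-oxopropyl)phosphonate, CC(=O)C(=[N+]=[N-])P(=O)(OC)OC
Why: The chelated aluminium hemiacetal should stop the reduction at the aldehyde level, and the Seyferth–Gilbert homologation in its Ohira–Bestmann form converts the liberated α-alkoxy aldehyde into the alkyne under carbonate conditions mild enough to leave the chiral-pool stereocentre untouched.

Step 2
Reactants: 3 (R)-4-ethynyl-2,2-dimethyl-1,3-dioxolane
Product: 5 3-[(4R)-2,2-dimethyl-1,3-dioxolan-4-yl]prop-2-yn-1-ol, via lithium acetylide 4 (not isolated)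
Conditions: n-BuLi, THF, −78 °C; then (CH2O)n, −78 °C → rt
Reagents that add atoms: formaldehyde (as paraformaldehyde), C=O
Why: Deprotonation of the terminal alkyne and addition of the acetylide to formaldehyde (hydroxymethylation) forms no stereocentre and does not touch the existing one.

Step 3
Reactants: 5 3-[(4R)-2,2-dimethyl-1,3-dioxolan-4-yl]prop-2-yn-1-ol
Product: 7 (Z)-3-[(4S)-2,2-dimethyl-1,3-dioxolan-4-yl]-3-iodoprop-2-en-1-ol, via cyclic vinylalanate 6 (not isolated)
Conditions: Red-Al, THF, 0 °C → rt; then I2, THF, −78 → 0 °C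
Reagents that add atoms: iodine, II
Why: Hydroxyl-directed trans-hydroalumination of the propargylic alcohol puts hydride on C2 and aluminium on C3 in a five-membered alkoxyaluminate, and iodinolysis of the C–Al bond with retention should give the (Z)-iodide only; the stereocentre is not involved (its descriptor changes by the priority rules alone).

Step 4
Reactants: 7 (Z)-3-[(4S)-2,2-dimethyl-1,3-dioxolan-4-yl]-3-iodoprop-2-en-1-ol
Product: 8 tert-butyl{[(2Z)-3-[(4S)-2,2-dimethyl-1,3-dioxolan-4-yl]-3-iodoprop-2-en-1-yl]oxy}diphenylsilane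
Conditions: TBDPSCl, imidazole, DMF, 0 °C → rt
Reagents that add atoms: tert-butyl(chloro)diphenylsilane, CC(C)(C)[Si](Cl)(c1ccccc1)c1ccccc1
Why: Imidazole-promoted silylation of the primary allylic alcohol (silyl ether formation) installs a group that should survive the organozinc coupling, aqueous acetic acid and SnCl4.

Step 5
Reactants: 9 4-benzyloxy-3-methoxybenzyl alcohol
Product: 10 4-benzyloxy-3-methoxybenzyl chloride
Conditions: SOCl2, CH2Cl2, 0 °C; used at once
Reagents that add atoms: thionyl chloride, O=S(Cl)Cl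
Why: Chlorodehydroxylation through the chlorosulfite is fast for this electron-rich benzylic alcohol at 0 °C and leaves the aryl benzyl ether intact.

Step 6
Reactants: 10 4-benzyloxy-3-methoxybenzyl chloride; 8 tert-butyl{[(2Z)-3-[(4S)-2,2-dimethyl-1,3-dioxolan-4-yl]-3-iodoprop-2-en-1-yl]oxy}diphenylsilane
Product: 12 tert-butyl{[(2E)-4-[4-(benzyloxy)-3-methoxyphenyl]-3-[(4R)-2,2-dimethyl-1,3-dioxolan-4-yl]but-2-en-1-yl]oxy}diphenylsilane, via benzylzinc chloride 11 (not isolated)
Conditions: Zn dust, LiCl, THF, 25 °C; solution transferred to 8, Pd(PPh3)4 (5 mol %), THF, 25 → 50 °C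
Reagents that add atoms: none
Why: LiCl-assisted zinc insertion gives the benzylic zinc reagent with little Wurtz coupling, and the Negishi sp3–sp2 coupling replaces iodide with retention of alkene geometry, so the benzyl group ends cis to the silyloxymethyl group ((E)-alkene).

Step 7
Reactants: 12 tert-butyl{[(2E)-4-[4-(benzyloxy)-3-methoxyphenyl]-3-[(4R)-2,2-dimethyl-1,3-dioxolan-4-yl]but-2-en-1-yl]oxy}diphenylsilane
Product: 13 (2R,3E)-3-[4-(benzyloxy)-3-methoxybenzyl]-5-[(tert-butyldiphenylsilyl)oxy]pent-3-ene-1,2-diol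
Conditions: AcOH/H2O (4:1), 40 °C
Reagents that add atoms: none
Why: Acid-catalysed hydrolysis of the terminal isopropylidene acetal (acetonide removal) should leave the TBDPS ether, the benzyl ether, the (E)-alkene and the carbinol stereocentre untouched.

Step 8
Reactants: 13 (2R,3E)-3-[4-(benzyloxy)-3-methoxybenzyl]-5-[(tert-butyldiphenylsilyl)oxy]pent-3-ene-1,2-diol; 14 4-benzyloxy-3-methoxybenzaldehyde
Product: 16 (2S,3R,4S)-2-[4-(benzyloxy)-3-methoxyphenyl]-4-[4-(benzyloxy)-3-methoxybenzyl]-3-{[(tert-butyldiphenylsilyl)oxy]methyl}tetrahydrofuran-4-carbaldehyde, via benzylidene acetal 15 (not isolated)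
Conditions: 14 (1.1 equiv), PPTS (cat.), benzene, reflux (Dean–Stark); evaporate; then SnCl4 (1.5 equiv), CH2Cl2, −78 → −40 °C; cold aq. NaHCO3 quench
Reagents that add atoms: none
Why: SnCl4 opens the acetal reversibly, and only the oxocarbenium ion on the primary oxygen can reach the alkene: its carbon (future C2) is attacked by the alkene CH (future C3) to give a tertiary oxan-4-yl cation at the benzyl-bearing carbon (future C4), and the ring CH2 (future C5) then shifts from the stannyloxy carbinol carbon to that cation, so the oxane contracts to the tetrahydrofuran and the carbinol carbon ends as the C4 formyl group. The closest known reaction type is the Prins cyclisation–pinacol rearrangement of allylic diol acetals to 3-acyltetrahydrofurans. The oxane closes 6-endo-trig through a chair; the tetrahydrofuran ring is not closed directly but arises from it by the 1,2-alkyl shift. C2 is set by the (E)-oxocarbenium geometry (aryl equatorial), C3 by the (E)-alkene geometry (silyloxymethyl equatorial, hence trans to aryl), C4 by suprafacial delivery of C2 and C5 to one alkene face (benzyl stays cis to the C3 arm, formyl cis to aryl), and the absolute sense by the (R)-carbinol, whose C–OSn bond is expected to lie equatorial, in the nodal plane of the developing cation. The step needs face selectivity without racemisation: the p-alkoxyaryl group makes the starting oxocarbenium ion far more stable than the formaldehyde-type ion of a 2-oxonia-Cope shift, the trisubstituted alkene gives a tertiary cation that is trapped at once by the pinacol shift, and the low temperature should keep the new p-alkoxybenzylic C2–O bond from ionising again.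

Step 9
Reactants: 16 (2S,3R,4S)-2-[4-(benzyloxy)-3-methoxyphenyl]-4-[4-(benzyloxy)-3-methoxybenzyl]-3-{[(tert-butyldiphenylsilyl)oxy]methyl}tetrahydrofuran-4-carbaldehyde
Product: 18 (2S,3R,4S)-2-[4-(benzyloxy)-3-methoxyphenyl]-4-[4-(benzyloxy)-3-methoxybenzyl]-3-{[(tert-butyldiphenylsilyl)oxy]methyl}tetrahydrofuran-4-ol, via tertiary formate 17 (not isolated)
Conditions: mCPBA, NaHCO3, CH2Cl2, 0 °C → rt; aq. Na2S2O3 work-up; then K2CO3 (cat.), MeOH, rt
Reagents that add atoms: 3-chloroperbenzoic acid, O=C(OO)c1cccc(Cl)c1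
Why: In the Baeyer–Villiger oxidation the fully substituted C4 should migrate in preference to hydrogen with retention of configuration, and the formate is then removed by transesterification with methanol; silyl and benzyl ethers are inert to both reagents.

Step 10
Reactants: 18 (2S,3R,4S)-2-[4-(benzyloxy)-3-methoxyphenyl]-4-[4-(benzyloxy)-3-methoxybenzyl]-3-{[(tert-butyldiphenylsilyl)oxy]methyl}tetrahydrofuran-4-ol
Product: 19 (2S,3R,4S)-2-[4-(benzyloxy)-3-methoxyphenyl]-4-[4-(benzyloxy)-3-methoxybenzyl]-3-(hydroxymethyl)tetrahydrofuran-4-ol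
Conditions: TBAF, THF, 0 °C → rt
Reagents that add atoms: none
Why: Fluoride-mediated desilylation, driven by Si–F bond formation, frees the primary alcohol without affecting the tertiary alcohol or the benzyl ethers.

Step 11
Reactants: 19 (2S,3R,4S)-2-[4-(benzyloxy)-3-methoxyphenyl]-4-[4-(benzyloxy)-3-methoxybenzyl]-3-(hydroxymethyl)tetrahydrofuran-4-ol
Product: 20 {(2S,3R,4S)-2-[4-(benzyloxy)-3-methoxyphenyl]-4-[4-(benzyloxy)-3-methoxybenzyl]-4-hydroxytetrahydrofuran-3-yl}methyl acetate
Conditions: Ac2O (1.2 equiv), pyridine, CH2Cl2, 0 °C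
Reagents that add atoms: acetic anhydride, CC(=O)OC(C)=O
Why: O-Acylation under these mild conditions is selective for the primary hydroxyl, since the hindered tertiary C4 hydroxyl does not react without forcing.

Step 12
Reactants: 20 {(2S,3R,4S)-2-[4-(benzyloxy)-3-methoxyphenyl]-4-[4-(benzyloxy)-3-methoxybenzyl]-4-hydroxytetrahydrofuran-3-yl}methyl acetate
Product: 21 olivil monoacetate, [(2S,3R,4S)-4-hydroxy-2-(4-hydroxy-3-methoxyphenyl)-4-(4-hydroxy-3-methoxybenzyl)tetrahydrofuran-3-yl]methyl acetate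
Conditions: H2 (1 atm), 10% Pd/C, EtOAc, rt, stopped after uptake of 2 equiv
Reagents that add atoms: none
Why: Catalytic hydrogenolysis of the two aryl benzyl ethers under neutral conditions should be much faster than cleavage of the cyclic benzylic C2–O bond, and it leaves the acetate, the tertiary alcohol and all stereocentres untouched.

**Compound list**

1 | methyl (S)-2,2-dimethyl-1,3-dioxolane-4-carboxylate | COC(=O)[C@@H]1COC(C)(C)O1 | starting material
2 | (S)-2,2-dimethyl-1,3-dioxolane-4-carbaldehyde | O=C[C@@H]1COC(C)(C)O1 | intermediate (not isolated)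
3 | (R)-4-ethynyl-2,2-dimethyl-1,3-dioxolane | C#C[C@@H]1COC(C)(C)O1 | intermediate
4 | lithium [(4R)-2,2-dimethyl-1,3-dioxolan-4-yl]acetylide | [Li]C#C[C@@H]1COC(C)(C)O1 | intermediate (not isolated)
5 | 3-[(4R)-2,2-dimethyl-1,3-dioxolan-4-yl]prop-2-yn-1-ol | OCC#C[C@@H]1COC(C)(C)O1 | intermediate
6 | sodium 3-[(4S)-2,2-dimethyl-1,3-dioxolan-4-yl]-2,2-bis(2-methoxyethoxy)-2,5-dihydro-1,2-oxaaluminol-2-uide (cyclic vinylalanate) | [Na+].COCCO[Al-]1(OCCOC)OCC=C1[C@@H]1COC(C)(C)O1 | intermediate (not isolated)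
7 | (Z)-3-[(4S)-2,2-dimethyl-1,3-dioxolan-4-yl]-3-iodoprop-2-en-1-ol | OC/C=C(\I)[C@@H]1COC(C)(C)O1 | intermediate
8 | tert-butyl{[(2Z)-3-[(4S)-2,2-dimethyl-1,3-dioxolan-4-yl]-3-iodoprop-2-en-1-yl]oxy}diphenylsilane | CC(C)(C)[Si](OC/C=C(\I)[C@@H]1COC(C)(C)O1)(c1ccccc1)c1ccccc1 | intermediate
9 | 4-benzyloxy-3-methoxybenzyl alcohol | COc1cc(CO)ccc1OCc1ccccc1 | starting material
10 | 4-benzyloxy-3-methoxybenzyl chloride | COc1cc(CCl)ccc1OCc1ccccc1 | intermediate
11 | (4-benzyloxy-3-methoxybenzyl)zinc chloride | COc1cc(C[Zn]Cl)ccc1OCc1ccccc1 | intermediate (not isolated)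
12 | tert-butyl{[(2E)-4-[4-(benzyloxy)-3-methoxyphenyl]-3-[(4R)-2,2-dimethyl-1,3-dioxolan-4-yl]but-2-en-1-yl]oxy}diphenylsilane | COc1cc(C/C(=C\CO[Si](c2ccccc2)(c2ccccc2)C(C)(C)C)[C@@H]2COC(C)(C)O2)ccc1OCc1ccccc1 | intermediate
13 | (2R,3E)-3-[4-(benzyloxy)-3-methoxybenzyl]-5-[(tert-butyldiphenylsilyl)oxy]pent-3-ene-1,2-diol | OC[C@H](O)/C(Cc1ccc(OCc2ccccc2)c(OC)c1)=C/CO[Si](c1ccccc1)(c1ccccc1)C(C)(C)C | intermediate
14 | 4-benzyloxy-3-methoxybenzaldehyde | COc1cc(C=O)ccc1OCc1ccccc1 | starting material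
15 | (4R)-2-[4-(benzyloxy)-3-methoxyphenyl]-4-[(2E)-1-[4-(benzyloxy)-3-methoxyphenyl]-4-[(tert-butyldiphenylsilyl)oxy]but-2-en-2-yl]-1,3-dioxolane (both C2 epimers) | COc1cc(C2OC[C@H](O2)/C(Cc2ccc(OCc3ccccc3)c(OC)c2)=C/CO[Si](c2ccccc2)(c2ccccc2)C(C)(C)C)ccc1OCc1ccccc1 | intermediate (not isolated)
16 | (2S,3R,4S)-2-[4-(benzyloxy)-3-methoxyphenyl]-4-[4-(benzyloxy)-3-methoxybenzyl]-3-{[(tert-butyldiphenylsilyl)oxy]methyl}tetrahydrofuran-4-carbaldehyde | COc1cc(C[C@@]2(C=O)CO[C@H](c3ccc(OCc4ccccc4)c(OC)c3)[C@H]2CO[Si](c3ccccc3)(c3ccccc3)C(C)(C)C)ccc1OCc1ccccc1 | intermediate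
17 | (2S,3R,4S)-2-[4-(benzyloxy)-3-methoxyphenyl]-4-[4-(benzyloxy)-3-methoxybenzyl]-3-{[(tert-butyldiphenylsilyl)oxy]methyl}tetrahydrofuran-4-yl formate | COc1cc(C[C@@]2(OC=O)CO[C@H](c3ccc(OCc4ccccc4)c(OC)c3)[C@H]2CO[Si](c3ccccc3)(c3ccccc3)C(C)(C)C)ccc1OCc1ccccc1 | intermediate (not isolated)
18 | (2S,3R,4S)-2-[4-(benzyloxy)-3-methoxyphenyl]-4-[4-(benzyloxy)-3-methoxybenzyl]-3-{[(tert-butyldiphenylsilyl)oxy]methyl}tetrahydrofuran-4-ol | COc1cc(C[C@@]2(O)CO[C@H](c3ccc(OCc4ccccc4)c(OC)c3)[C@H]2CO[Si](c3ccccc3)(c3ccccc3)C(C)(C)C)ccc1OCc1ccccc1 | intermediate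
19 | (2S,3R,4S)-2-[4-(benzyloxy)-3-methoxyphenyl]-4-[4-(benzyloxy)-3-methoxybenzyl]-3-(hydroxymethyl)tetrahydrofuran-4-ol | COc1cc(C[C@@]2(O)CO[C@H](c3ccc(OCc4ccccc4)c(OC)c3)[C@H]2CO)ccc1OCc1ccccc1 | intermediate
20 | {(2S,3R,4S)-2-[4-(benzyloxy)-3-methoxyphenyl]-4-[4-(benzyloxy)-3-methoxybenzyl]-4-hydroxytetrahydrofuran-3-yl}methyl acetate | COc1cc(C[C@@]2(O)CO[C@H](c3ccc(OCc4ccccc4)c(OC)c3)[C@H]2COC(C)=O)ccc1OCc1ccccc1 | intermediate
21 | olivil monoacetate, [(2S,3R,4S)-4-hydroxy-2-(4-hydroxy-3-methoxyphenyl)-4-(4-hydroxy-3-methoxybenzyl)tetrahydrofuran-3-yl]methyl acetate | COc1cc(C[C@@]2(O)CO[C@H](c3ccc(O)c(OC)c3)[C@H]2COC(C)=O)ccc1O | target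

**Step count**

Total: 12 steps. Longest linear sequence: 11 steps (steps 1–4 and 6–12, from 1 to 21).

**Steps most likely to fail**

Step 8. What may go wrong: the chirality of the carbinol centre may be passed on incompletely, either by cyclisation through the chair with an axial stannyloxy group or by a reversible 2-oxonia-Cope shift before ring closure. The new p-alkoxybenzylic C2–O bond may also ionise again under the Lewis acid. A clean reversal of the facial sense would only call for the enantiomer of 1. Fallback, setting out from 14 (with 10 as the alkylating agent) and returning at 18: a lactone route in which no stereocentre is sacrificed. (S)-4-Benzyl-2-oxazolidinone is N-acylated (n-BuLi, methyl 4-chloro-4-oxobutanoate) to succinyl imide F1. Its dibutylboron enolate (Bu2BOTf, i-Pr2NEt) adds to 14 in an Evans syn-aldol reaction to give aldol adduct F2, which closes with loss of methanol to trans-lactone imide F3 (catalytic acid if needed). LiOH/H2O2 removes the auxiliary to give lactone acid F4, BH3·SMe2 reduces the acid in preference to the lactone to hydroxymethyl lactone F5, and TBDPSCl/imidazole gives silyl ether F6. The lithium enolate (LiHMDS, −78 °C) is alkylated with 10 (NaI) anti to the C3 arm to give benzyl lactone F7. Its potassium enolate (KHMDS) is hydroxylated with 2-(phenylsulfonyl)-3-phenyloxaziridine, again anti to the C3 arm, so that hydroxyl ends trans and benzyl cis to the silyloxymethyl group in hydroxy lactone F8. LiBH4 opens the lactone to triol F9, and brief treatment with catalytic CSA closes the ring through the p-benzyloxybenzylic cation with the 2,3-trans preference, giving 18.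

Step 3. What may go wrong: the vinylalanate may expel the neighbouring dioxolane oxygen (β-elimination to an allene with opening of the acetonide) or lose its C–Al bond by protonolysis before the iodine arrives. Fallback, setting out from 5 and returning at 7: ruthenium-catalysed trans-hydrosilylation of 5 with benzyldimethylsilane ([Cp*Ru(MeCN)3]PF6, acetone, 0 °C) avoids any carbanionic intermediate and should place silicon on the alkyne carbon remote from the hydroxyl, giving (Z)-vinylsilane F10. Iododesilylation with N-iodosuccinimide in hexafluoroisopropanol at 0 °C exchanges silicon for iodine with retention and leads back to 7.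

Step 9. What may go wrong: in the Criegee adduct of the aldehyde, hydride migration may compete with migration of the fully substituted C4, which drains material into the carboxylic acid. Fallback, setting out from 16 and returning at 18: the formyl group is first turned into an acetyl group, for which only C4 can migrate efficiently. MeMgBr adds to 16 to give secondary carbinol F11 (both carbinol epimers), and Dess–Martin periodinane oxidises it to methyl ketone F12. Baeyer–Villiger oxidation (buffered mCPBA, or CF3CO3H/Na2HPO4 if slow) gives tertiary acetate F13 with retention at C4, and DIBAL-H at −78 °C removes the acetyl group to return 18.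

**Further compounds**

F1 | step 8 | (S)-4-benzyl-3-(4-methoxy-4-oxobutanoyl)-1,3-oxazolidin-2-one | COC(=O)CCC(=O)N1C(=O)OC[C@@H]1Cc1ccccc1
F2 | step 8 | methyl (3S,4S)-3-{[(4S)-4-benzyl-2-oxo-1,3-oxazolidin-3-yl]carbonyl}-4-[4-(benzyloxy)-3-methoxyphenyl]-4-hydroxybutanoate | COC(=O)C[C@H](C(=O)N1C(=O)OC[C@@H]1Cc1ccccc1)[C@H](O)c1ccc(OCc2ccccc2)c(OC)c1
F3 | step 8 | (4S)-4-benzyl-3-{[(2S,3S)-2-[4-(benzyloxy)-3-methoxyphenyl]-5-oxotetrahydrofuran-3-yl]carbonyl}-1,3-oxazolidin-2-one | C1C(=O)O[C@H](c2ccc(OCc3ccccc3)c(OC)c2)[C@H]1C(=O)N1C(=O)OC[C@@H]1Cc1ccccc1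
F4 | step 8 | (2S,3S)-2-[4-(benzyloxy)-3-methoxyphenyl]-5-oxotetrahydrofuran-3-carboxylic acid | C1C(=O)O[C@H](c2ccc(OCc3ccccc3)c(OC)c2)[C@H]1C(=O)O
F5 | step 8 | (4R,5S)-5-[4-(benzyloxy)-3-methoxyphenyl]-4-(hydroxymethyl)dihydrofuran-2(3H)-one | C1C(=O)O[C@H](c2ccc(OCc3ccccc3)c(OC)c2)[C@H]1CO
F6 | step 8 | (4R,5S)-5-[4-(benzyloxy)-3-methoxyphenyl]-4-{[(tert-butyldiphenylsilyl)oxy]methyl}dihydrofuran-2(3H)-one | C1C(=O)O[C@H](c2ccc(OCc3ccccc3)c(OC)c2)[C@H]1CO[Si](c1ccccc1)(c1ccccc1)C(C)(C)C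
F7 | step 8 | (3S,4R,5S)-3-[4-(benzyloxy)-3-methoxybenzyl]-5-[4-(benzyloxy)-3-methoxyphenyl]-4-{[(tert-butyldiphenylsilyl)oxy]methyl}dihydrofuran-2(3H)-one | COc1cc(C[C@@H]2C(=O)O[C@H](c3ccc(OCc4ccccc4)c(OC)c3)[C@H]2CO[Si](c3ccccc3)(c3ccccc3)C(C)(C)C)ccc1OCc1ccccc1
F8 | step 8 | (3S,4R,5S)-3-[4-(benzyloxy)-3-methoxybenzyl]-5-[4-(benzyloxy)-3-methoxyphenyl]-4-{[(tert-butyldiphenylsilyl)oxy]methyl}-3-hydroxydihydrofuran-2(3H)-one | COc1cc(C[C@@]2(O)C(=O)O[C@H](c3ccc(OCc4ccccc4)c(OC)c3)[C@H]2CO[Si](c3ccccc3)(c3ccccc3)C(C)(C)C)ccc1OCc1ccccc1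
F9 | step 8 | (2S,3R,4S)-2-[4-(benzyloxy)-3-methoxybenzyl]-4-[4-(benzyloxy)-3-methoxyphenyl]-3-{[(tert-butyldiphenylsilyl)oxy]methyl}butane-1,2,4-triol | COc1cc(C[C@@](O)(CO)[C@H](CO[Si](c2ccccc2)(c2ccccc2)C(C)(C)C)[C@H](O)c2ccc(OCc3ccccc3)c(OC)c2)ccc1OCc1ccccc1
F10 | step 3 | (Z)-3-[benzyl(dimethyl)silyl]-3-[(4S)-2,2-dimethyl-1,3-dioxolan-4-yl]prop-2-en-1-ol | OC/C=C(\[Si](C)(C)Cc1ccccc1)[C@@H]1COC(C)(C)O1
F11 | step 9 | 1-[(2S,3R,4S)-2-[4-(benzyloxy)-3-methoxyphenyl]-4-[4-(benzyloxy)-3-methoxybenzyl]-3-{[(tert-butyldiphenylsilyl)oxy]methyl}tetrahydrofuran-4-yl]ethanol (both carbinol epimers) | COc1cc(C[C@@]2(C(C)O)CO[C@H](c3ccc(OCc4ccccc4)c(OC)c3)[C@H]2CO[Si](c3ccccc3)(c3ccccc3)C(C)(C)C)ccc1OCc1ccccc1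
F12 | step 9 | 1-[(2S,3R,4S)-2-[4-(benzyloxy)-3-methoxyphenyl]-4-[4-(benzyloxy)-3-methoxybenzyl]-3-{[(tert-butyldiphenylsilyl)oxy]methyl}tetrahydrofuran-4-yl]ethanone | COc1cc(C[C@@]2(C(C)=O)CO[C@H](c3ccc(OCc4ccccc4)c(OC)c3)[C@H]2CO[Si](c3ccccc3)(c3ccccc3)C(C)(C)C)ccc1OCc1ccccc1
F13 | step 9 | (2S,3R,4S)-2-[4-(benzyloxy)-3-methoxyphenyl]-4-[4-(benzyloxy)-3-methoxybenzyl]-3-{[(tert-butyldiphenylsilyl)oxy]methyl}tetrahydrofuran-4-yl acetate | COc1cc(C[C@@]2(OC(C)=O)CO[C@H](c3ccc(OCc4ccccc4)c(OC)c3)[C@H]2CO[Si](c3ccccc3)(c3ccccc3)C(C)(C)C)ccc1OCc1ccccc1
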